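**Retrosynthetic overview**
1. Target ⇒ its bis-benzyl ether; the last step is hydrogenolysis of the two benzyl ethers on ring A.
2. Diaryl ether C–O bond ⇒ ring A as 2,4-bis(benzyloxy)-6-pentylbenzoic acid plus ring B as methyl 2-hydroxy-4-methoxy-6-pentanoylbenzoate, joined by a new light-driven, copper-mediated decarboxylative aryloxylation (the carbon that carried CO2H receives the oxygen).
3. Ring A acid ⇒ olivetol: O-benzylation, Vilsmeier formylation between pentyl and OBn, Pinnick oxidation.
4. Ring B phenol ⇒ 3,5-dimethoxybenzonitrile: butyl Grignard addition, bromination ortho to the ketone, methoxycarbonylation, chelation-controlled cleavage of the methyl ether ortho to the ester.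
5. No ring is formed; both benzene rings are bought. The ring A piece and the ring B piece are made in parallel, joined, then deprotected.

Assumption: the target has no stereocentre and is achiral, so there is no enantiomer to select; the SMILES is taken as drawn.

**Route**

Step 1
Reactants: 1 olivetol (5-pentylbenzene-1,3-diol)
Product: 2 1,3-bis(benzyloxy)-5-pentylbenzene
Conditions: BnBr (2.4 equiv), K2CO3, DMF, 60 °C
Reagents that add atoms: benzyl bromide, BrCc1ccccc1
Why: Williamson ether synthesis; both phenols are O-alkylated cleanly under carbonate base.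

Step 2
Reactants: 2 1,3-bis(benzyloxy)-5-pentylbenzene
Product: 4 2,4-bis(benzyloxy)-6-pentylbenzaldehyde, via iminium dichlorophosphate 3 (not isolated)
Conditions: POCl3 (1.5 equiv), DMF, 0 → 70 °C; then H2O, 50 °C
Reagents that add atoms: N,N-dimethylformamide, CN(C)C=O; water, O
Why: Vilsmeier–Haack formylation; the electrophile enters para to one benzyloxy group and ortho to the other (next to the pentyl chain), because the position between the two benzyloxy groups is more hindered, as is known for orcinol and olivetol diethers.

Step 3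
Reactants: 4 2,4-bis(benzyloxy)-6-pentylbenzaldehyde
Product: 5 2,4-bis(benzyloxy)-6-pentylbenzoic acid
Conditions: NaClO2, NaH2PO4, 2-methyl-2-butene, t-BuOH/H2O, rt
Reagents that add atoms: sodium chlorite, [Na+].[O-]Cl=O
Why: Pinnick oxidation; chlorite converts the hindered aldehyde to the acid without touching the benzyl ethers, and the alkene scavenger prevents chlorination of the electron-rich ring.

Step 4
Reactants: 6 3,5-dimethoxybenzonitrile
Product: 8 1-(3,5-dimethoxyphenyl)pentan-1-one, via bromomagnesium ketiminate 7 (not isolated)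
Conditions: n-BuMgBr (1.5 equiv), THF, 0 → 65 °C; then 2 M HCl, rt
Reagents that add atoms: n-butylmagnesium bromide, CCCC[Mg]Br; water, O
Why: Grignard addition to a nitrile stops after one addition at the N-metallated imine, which aqueous acid hydrolyses to the ketone.

Step 5
Reactants: 8 1-(3,5-dimethoxyphenyl)pentan-1-one
Product: 9 1-(2-bromo-3,5-dimethoxyphenyl)pentan-1-one
Conditions: NBS (1.05 equiv), MeCN, 0 °C → rt, dark
Reagents that add atoms: N-bromosuccinimide, O=C1CCC(=O)N1Br
Why: Electrophilic aromatic bromination; 3,5-dimethoxyaryl carbonyl compounds brominate at the position para to one methoxy and ortho to the acyl group, not between the two methoxy groups, and polar non-acidic conditions disfavour α-bromination of the ketone.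

Step 6
Reactants: 9 1-(2-bromo-3,5-dimethoxyphenyl)pentan-1-one
Product: 10 methyl 2,4-dimethoxy-6-pentanoylbenzoate
Conditions: Pd(OAc)2 (5 mol %), Xantphos (7.5 mol %), CO (5 bar), Et3N, MeOH/DMF (1:2), 90 °C
Reagents that add atoms: carbon monoxide, [C-]#[O+]; methanol, CO
Why: Palladium-catalysed methoxycarbonylation of an aryl bromide (Heck carbonylation); the wide-bite-angle ligand supports carbonylation of the hindered bromide and excess methanol delivers the open-chain methyl ester.

Step 7
Reactants: 10 methyl 2,4-dimethoxy-6-pentanoylbenzoate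
Product: 12 methyl 2-hydroxy-4-methoxy-6-pentanoylbenzoate, via dichloroboryl ether 11 (not isolated)
Conditions: BCl3 (1.2 equiv), CH2Cl2, −78 → 0 °C; then H2O
Reagents that add atoms: none
Why: Chelation-controlled Lewis-acid demethylation; boron bound to the ester carbonyl cleaves only the methoxy group ortho to it, so the para methoxy group and the methyl ester survive.

Step 8
Reactants: 5 2,4-bis(benzyloxy)-6-pentylbenzoic acid; 12 methyl 2-hydroxy-4-methoxy-6-pentanoylbenzoate
Product: 16 methyl 2-[2,4-bis(benzyloxy)-6-pentylphenoxy]-4-methoxy-6-pentanoylbenzoate, via mixed copper carboxylate Cu(O2CAr)(OAr′) 13 (not isolated), via aryl radical 14 (not isolated), via arylcopper triflate ArCu(OTf)(OAr′) 15 (not isolated)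
Conditions: 5 (1.0 equiv), 12 (1.5 equiv), LiOt-Bu (2.5 equiv), Cu(OTf)2 (2.5 equiv), MeCN, 405 nm LEDs, 30 °C, N2
Reagents that add atoms: none
Why: Proposed new method: acid 5 and the chelating salicylate-type phenol 12 load onto divalent copper as complex 13; excitation of its carboxylate-to-copper charge-transfer band gives an aroyloxyl radical that loses CO2 to σ-aryl radical 14, so the oxygen must end up on the former carboxyl carbon; a second divalent copper phenoxide captures 14 as trivalent arylcopper aryloxide 15, and C–O reductive elimination gives 16; the electron-poor chelated phenoxide resists oxidation and should outcompete carboxylate in the reductive elimination; the closest known reaction type is copper LMCT decarboxylative functionalisation of benzoic acids (hydroxylation through aryl esters, halogenation, borylation) combined with the Chan–Lam/Ullmann C–O reductive elimination from trivalent copper, and the use of a phenol as the oxygen partner to make a diaryl ether is new.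

Step 9
Reactants: 16 methyl 2-[2,4-bis(benzyloxy)-6-pentylphenoxy]-4-methoxy-6-pentanoylbenzoate
Product: 17 methyl 2-(2,4-dihydroxy-6-pentylphenoxy)-4-methoxy-6-pentanoylbenzoate (target)
Conditions: H2 (1 atm), 10% Pd/C, EtOAc, rt
Reagents that add atoms: none
Why: Hydrogenolysis of benzyl aryl ethers; under neutral conditions at 1 atm the hindered aryl ketone, diaryl ether, methyl ester and methyl ether are left intact.

**Compound list**
1 | olivetol (5-pentylbenzene-1,3-diol) | CCCCCc1cc(O)cc(O)c1 | starting material
2 | 1,3-bis(benzyloxy)-5-pentylbenzene | CCCCCc1cc(OCc2ccccc2)cc(OCc2ccccc2)c1 | intermediate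
3 | N-[2,4-bis(benzyloxy)-6-pentylbenzylidene]-N-methylmethanaminium dichlorophosphate (not isolated) | CCCCCc1cc(OCc2ccccc2)cc(OCc2ccccc2)c1C=[N+](C)C.[O-]P(=O)(Cl)Cl | intermediate
4 | 2,4-bis(benzyloxy)-6-pentylbenzaldehyde | CCCCCc1cc(OCc2ccccc2)cc(OCc2ccccc2)c1C=O | intermediate
5 | 2,4-bis(benzyloxy)-6-pentylbenzoic acid | CCCCCc1cc(OCc2ccccc2)cc(OCc2ccccc2)c1C(=O)O | intermediate
6 | 3,5-dimethoxybenzonitrile | COc1cc(OC)cc(C#N)c1 | starting material
7 | bromomagnesium salt of 1-(3,5-dimethoxyphenyl)pentan-1-imine (not isolated) | CCCCC(=N[Mg]Br)c1cc(OC)cc(OC)c1 | intermediate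
8 | 1-(3,5-dimethoxyphenyl)pentan-1-one | CCCCC(=O)c1cc(OC)cc(OC)c1 | intermediate
9 | 1-(2-bromo-3,5-dimethoxyphenyl)pentan-1-one | CCCCC(=O)c1cc(OC)cc(OC)c1Br | intermediate
10 | methyl 2,4-dimethoxy-6-pentanoylbenzoate | CCCCC(=O)c1cc(OC)cc(OC)c1C(=O)OC | intermediate
11 | methyl 2-(dichloroboryloxy)-4-methoxy-6-pentanoylbenzoate (not isolated) | CCCCC(=O)c1cc(OC)cc(OB(Cl)Cl)c1C(=O)OC | intermediate
12 | methyl 2-hydroxy-4-methoxy-6-pentanoylbenzoate | CCCCC(=O)c1cc(OC)cc(O)c1C(=O)OC | intermediate
13 | mixed divalent copper complex Cu(O2CAr)(OAr′), Ar = 2,4-bis(benzyloxy)-6-pentylphenyl, OAr′ = phenoxide of 12 (not isolated) | CCCCCc1cc(OCc2ccccc2)cc(OCc2ccccc2)c1C(=O)O[Cu]Oc1cc(OC)cc(C(=O)CCCC)c1C(=O)OC | intermediate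
14 | 2,4-bis(benzyloxy)-6-pentylphenyl radical (not isolated) | CCCCCc1cc(OCc2ccccc2)cc(OCc2ccccc2)[c]1 | intermediate
15 | trivalent arylcopper complex ArCu(OTf)(OAr′) (not isolated) | CCCCCc1cc(OCc2ccccc2)cc(OCc2ccccc2)c1[Cu](OS(=O)(=O)C(F)(F)F)Oc1cc(OC)cc(C(=O)CCCC)c1C(=O)OC | intermediate
16 | methyl 2-[2,4-bis(benzyloxy)-6-pentylphenoxy]-4-methoxy-6-pentanoylbenzoate | CCCCCc1cc(OCc2ccccc2)cc(OCc2ccccc2)c1Oc1cc(OC)cc(C(=O)CCCC)c1C(=O)OC | intermediate
17 | methyl 2-(2,4-dihydroxy-6-pentylphenoxy)-4-methoxy-6-pentanoylbenzoate | CCCCCc1cc(O)cc(O)c1Oc1cc(OC)cc(C(=O)CCCC)c1C(=O)OC | target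

**Totals and risks**

Total step count: 9. Longest linear sequence: 6 (steps 4, 5, 6, 7, 8, 9).

The three steps most likely to fail:

Step 8 (the proposed new coupling). Likely failure modes:
- The electron-rich aroyloxyl radical may lose CO2 slowly or return the electron.
- Protodecarboxylation would give 2.
- The carboxylate of 5 may act as the oxygen partner and give an aryl ester.
- Radical 14 may take a hydrogen from the pentyl chain or add to a benzyl ring before copper captures it.
- The valerophenone unit of 12 and 16 is open to Norrish type 2 cleavage; 405 nm light, where the ketone barely absorbs, and the triplet-quenching excess of divalent copper are chosen against this.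

The fallback uses known chemistry with the polarity reversed; it sets out from 4 and 12 and comes back at 16. Baeyer–Villiger (Dakin-type) oxidation of aldehyde 4 with mCPBA in CH2Cl2 gives 2,4-bis(benzyloxy)-6-pentylphenyl formate F1. K2CO3 in MeOH cleaves it to 2,4-bis(benzyloxy)-6-pentylphenol F2. Phenol 12 is treated with Tf2O and pyridine in CH2Cl2 at 0 °C to give methyl 4-methoxy-6-pentanoyl-2-(trifluoromethylsulfonyloxy)benzoate F3. Palladium-catalysed diaryl ether coupling of F2 with F3 (Pd(OAc)2, tBuXPhos, K3PO4, toluene, 100 °C; zerovalent palladium forms in the flask) joins the electron-rich phenol to the ester-activated triflate and gives 16.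

Step 6 (carbonylation of a di-ortho-substituted, electron-rich aryl bromide next to a ketone). Oxidative addition may be slow, and the ketone can divert the reaction to a 3-butylidenephthalide. The fallback avoids cross-coupling altogether; it sets out from 8 and comes back at 10. Rieche formylation of ketone 8 (Cl2CHOMe, TiCl4, CH2Cl2, 0 °C) passes through 1-{2-[chloro(methoxy)methyl]-3,5-dimethoxyphenyl}pentan-1-one F4, which is hydrolysed on work-up to 2,4-dimethoxy-6-pentanoylbenzaldehyde F5. Pinnick oxidation (NaClO2, NaH2PO4, 2-methyl-2-butene) gives 2,4-dimethoxy-6-pentanoylbenzoic acid F6. Alkylation of its carboxylate with MeI and K2CO3 in DMF gives the open-chain ester 10 rather than the cyclic pseudo-ester.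

Step 9 (last step on the most valuable material). The aryl ketone may be partly reduced, and the electron-rich triol-type ring A is sensitive once freed. The fallback replaces reductive cleavage by a non-reductive Lewis-acid benzyl transfer; it sets out from 16 and comes back at 17. Treatment of 16 with BCl3 and pentamethylbenzene in CH2Cl2 at −78 °C moves both benzyl groups onto the scavenger arene. The ring B methoxy group is not ortho to a carbonyl and stays. This fallback makes no new compound (none F0).

**Further compounds**
F1 | step 8 | 2,4-bis(benzyloxy)-6-pentylphenyl formate | CCCCCc1cc(OCc2ccccc2)cc(OCc2ccccc2)c1OC=O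
F2 | step 8 | 2,4-bis(benzyloxy)-6-pentylphenol | CCCCCc1cc(OCc2ccccc2)cc(OCc2ccccc2)c1O
F3 | step 8 | methyl 4-methoxy-6-pentanoyl-2-(trifluoromethylsulfonyloxy)benzoate | CCCCC(=O)c1cc(OC)cc(OS(=O)(=O)C(F)(F)F)c1C(=O)OC
F4 | step 6 | 1-{2-[chloro(methoxy)methyl]-3,5-dimethoxyphenyl}pentan-1-one | CCCCC(=O)c1cc(OC)cc(OC)c1C(Cl)OC
F5 | step 6 | 2,4-dimethoxy-6-pentanoylbenzaldehyde | CCCCC(=O)c1cc(OC)cc(OC)c1C=O
F6 | step 6 | 2,4-dimethoxy-6-pentanoylbenzoic acid | CCCCC(=O)c1cc(OC)cc(OC)c1C(=O)O
F0 | step 9 | none | none
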